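**Retrosynthetic overview**

- Endgame: the formyl carbon is attached to C1′ last, by C1′–B → C1′–CH2–B (Matteson) → CH2OH → CHO. The C3 acetate and the angelate on C1″ are installed before that, on the stable alkenylboronate.
- Key disconnection: the C2–C3 bond of the dihydrofuran ring (ring B: O1–C2–C3–C3a–C7a), formed together with a C1′–B bond by copper-catalysed borylative cyclisation of an ortho-formyl aryl allenyl ether. The structural feature behind this is that C2 holds ring oxygen O1 and the 1,1-disubstituted alkene carbon C1′ and is bonded to the benzylic carbinol carbon C3, which sits ortho to O1 on ring A. That is the pattern left when the oxygen-bearing end of a 2-metalloallyl unit attacks an aldehyde ortho to that oxygen.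
- Precursor: from methyl 5-acetylsalicylate by O-propargylation, asymmetric transfer hydrogenation (sets C1″), silylation, ester reduction, propargyl-to-allenyl isomerisation at the benzylic alcohol level, and MnO2 oxidation.
- Ring order: ring A (benzene) is purchased; ring B is the only ring formed, in step 7.

Key step: step 7

Assumption: the absolute sense of induction of the Ph-BPE–copper catalyst in this cyclisation is taken by analogy with intermolecular allylcopper additions; (S,S)-Ph-BPE is written, and the (R,R)-ligand would be used instead if it favoured the (2S,3S) ring.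

**Route**

Step 1
Reactants: 1 methyl 5-acetyl-2-hydroxybenzoate (methyl 5-acetylsalicylate); 2 propargyl bromide
Product: 3 methyl 5-acetyl-2-(prop-2-yn-1-yloxy)benzoate
Conditions: K2CO3, DMF, rt
Reagents that add atoms: none
Why: Williamson ether synthesis, in which the salicylate phenoxide displaces the propargylic bromide by SN2 while the ketone and the ester are inert to carbonate.

Step 2
Reactants: 3 methyl 5-acetyl-2-(prop-2-yn-1-yloxy)benzoate
Product: 4 methyl 5-[(1R)-1-hydroxyethyl]-2-(prop-2-yn-1-yloxy)benzoate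
Conditions: RuCl[(R,R)-TsDPEN](p-cymene) (1 mol%), HCO2H/Et3N (5:2), CH2Cl2, 30 °C
Reagents that add atoms: none
Why: Noyori–Ikariya asymmetric transfer hydrogenation of an aryl methyl ketone, in which the (R,R)-catalyst delivers hydride to the Si face and should give the (R)-carbinol as it does for acetophenone, leaving the ester, the aryl ether and the alkyne unreduced.

Step 3
Reactants: 4 methyl 5-[(1R)-1-hydroxyethyl]-2-(prop-2-yn-1-yloxy)benzoate
Product: 5 methyl 5-[(1R)-1-(tert-butyldimethylsilyloxy)ethyl]-2-(prop-2-yn-1-yloxy)benzoate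
Conditions: TBSCl, imidazole, DMF, rt
Reagents that add atoms: tert-butyldimethylsilyl chloride, CC(C)(C)[Si](C)(C)Cl
Why: imidazole-mediated silylation of a secondary alcohol, which touches only the O–H bond and so keeps the stereocentre, and gives an ether that withstands hydride, alkoxide base and the copper step.

Step 4
Reactants: 5 methyl 5-[(1R)-1-(tert-butyldimethylsilyloxy)ethyl]-2-(prop-2-yn-1-yloxy)benzoate
Product: 6 {5-[(1R)-1-(tert-butyldimethylsilyloxy)ethyl]-2-(prop-2-yn-1-yloxy)phenyl}methanol
Conditions: LiAlH4, THF, 0 °C; then H2O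
Reagents that add atoms: none
Why: LiAlH4 reduction of the aryl ester to the benzylic alcohol at 0 °C, which the silyl ether and the propargyl ether tolerate, and which removes any electrophilic carbonyl from the position ortho to the propargyl ether before the base step.

Step 5
Reactants: 6 {5-[(1R)-1-(tert-butyldimethylsilyloxy)ethyl]-2-(prop-2-yn-1-yloxy)phenyl}methanol
Product: 7 {5-[(1R)-1-(tert-butyldimethylsilyloxy)ethyl]-2-(propa-1,2-dien-1-yloxy)phenyl}methanol
Conditions: KOtBu (1.5 equiv), THF, 0 °C to rt; H2O quench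
Reagents that add atoms: none
Why: base-mediated propargyl-to-allenyl ether isomerisation (1,3-prototropic shift through the propargyl/allenyl anion, stopping at the aryloxyallene), run on the benzylic alkoxide because the carbanion next to the ether oxygen would add to an ortho-formyl group if the aldehyde were already present.

Step 6
Reactants: 7 {5-[(1R)-1-(tert-butyldimethylsilyloxy)ethyl]-2-(propa-1,2-dien-1-yloxy)phenyl}methanol
Product: 8 5-[(1R)-1-(tert-butyldimethylsilyloxy)ethyl]-2-(propa-1,2-dien-1-yloxy)benzaldehyde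
Conditions: MnO2 (activated, excess), CH2Cl2, rt
Reagents that add atoms: none
Why: MnO2 oxidation of a benzylic alcohol to the aldehyde under neutral heterogeneous conditions, which the acid-sensitive allenyl ether and the silyl ether should survive and which does not over-oxidise.

Step 7
Reactants: 8 5-[(1R)-1-(tert-butyldimethylsilyloxy)ethyl]-2-(propa-1,2-dien-1-yloxy)benzaldehyde; 9 bis(pinacolato)diboron
Product: 11 (2R,3R)-5-[(1R)-1-(tert-butyldimethylsilyloxy)ethyl]-2-[1-(pinacolatoboryl)ethenyl]-2,3-dihydro-1-benzofuran-3-ol, via C3-O-boryl ether of the cyclised alcohol 10 (not isolated)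
Conditions: CuCl (5 mol%), (S,S)-Ph-BPE [1,2-bis((2S,5S)-2,5-diphenylphospholan-1-yl)ethane] (6 mol%), NaOtBu (15 mol%), THF, 0 °C to rt; then aq NH4Cl
Reagents that add atoms: none
Why: The ligated copper boryl formed from CuCl, NaOtBu and 9 inserts the unsubstituted C=C of the allene syn, approaching anti to the ArO substituent and delivering boron to the sp carbon, which gives the (Z)-configured γ-aryloxy-β-boryl allylcopper with copper on the CH2 terminus. This species attacks the ortho-formyl group through its oxygen-bearing carbon in a closed six-membered chair, forming C2–C3 and closing ring B in the 5-exo-trig mode; the copper alkoxide is then borylated by 9 to give 10 and return the copper boryl, and the O–B bond is hydrolysed on work-up. The closest known reaction type is the copper-catalysed borylative coupling of monosubstituted allenes, heteroatom-substituted ones included, with aldehydes and ketones, together with its intramolecular allene–ketone variant. The 2,3-cis relationship follows from the Z geometry, which puts the aryloxy group axial in the chair, and from the short O1–C7a–C3a tether, which can then reach only an equatorial aldehyde aryl group; the absolute configuration (2R,3R) is set by the Ph-BPE ligand, which must select the Si face of the formyl group, the remote silyloxyethyl centre being a spectator. The step needs borylcupration of the allene to outrun insertion of C=O into the Cu–B bond and to avoid the enol-ether C=C, which the unhindered terminal allene bond and the deactivated ortho-alkoxybenzaldehyde should secure, and the intramolecular capture should be faster than E/Z equilibration or protonation of the allylcopper.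

Step 8
Reactants: 11 (2R,3R)-5-[(1R)-1-(tert-butyldimethylsilyloxy)ethyl]-2-[1-(pinacolatoboryl)ethenyl]-2,3-dihydro-1-benzofuran-3-ol
Product: 12 (2R,3R)-5-[(1R)-1-(tert-butyldimethylsilyloxy)ethyl]-2-[1-(pinacolatoboryl)ethenyl]-2,3-dihydro-1-benzofuran-3-yl acetate
Conditions: Ac2O, pyridine, DMAP (cat.), CH2Cl2, 0 °C to rt
Reagents that add atoms: acetic anhydride, CC(=O)OC(C)=O
Why: DMAP-catalysed acetylation of the secondary benzylic alcohol with retention (only O–H reacts), under base mild enough to leave the alkenylboronate and the silyl ether alone and not to eliminate AcOH to the benzofuran.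

Step 9
Reactants: 12 (2R,3R)-5-[(1R)-1-(tert-butyldimethylsilyloxy)ethyl]-2-[1-(pinacolatoboryl)ethenyl]-2,3-dihydro-1-benzofuran-3-yl acetate
Product: 13 (2R,3R)-5-[(1R)-1-hydroxyethyl]-2-[1-(pinacolatoboryl)ethenyl]-2,3-dihydro-1-benzofuran-3-yl acetate
Conditions: TBAF, AcOH (1:1), THF, 0 °C to rt
Reagents that add atoms: none
Why: fluoride cleavage of the Si–O bond, buffered with AcOH so that the acetate neither migrates nor eliminates, the pinacol boronate is only reversibly complexed, and the ionisable para-alkoxybenzylic centre is not exposed to acid.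

Step 10
Reactants: 13 (2R,3R)-5-[(1R)-1-hydroxyethyl]-2-[1-(pinacolatoboryl)ethenyl]-2,3-dihydro-1-benzofuran-3-yl acetate; 14 angelic acid
Product: 16 (1R)-1-{(2R,3R)-3-acetoxy-2-[1-(pinacolatoboryl)ethenyl]-2,3-dihydro-1-benzofuran-5-yl}ethyl (2Z)-2-methylbut-2-enoate, via angelic 2,4,6-trichlorobenzoic anhydride 15 (not isolated)
Conditions: 2,4,6-Cl3C6H2COCl, Et3N, toluene, rt; then 13, 75 °C (no DMAP)
Reagents that add atoms: none
Why: Yamaguchi esterification through the mixed anhydride, in which the alcohol attacks the less hindered angeloyl carbonyl with retention at the carbinol, and omitting DMAP suppresses the addition–elimination path that turns angelates (Z) into tiglates (E).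

Step 11
Reactants: 16 (1R)-1-{(2R,3R)-3-acetoxy-2-[1-(pinacolatoboryl)ethenyl]-2,3-dihydro-1-benzofuran-5-yl}ethyl (2Z)-2-methylbut-2-enoate
Product: 18 (1R)-1-{(2R,3R)-3-acetoxy-2-[3-(pinacolatoboryl)prop-1-en-2-yl]-2,3-dihydro-1-benzofuran-5-yl}ethyl (2Z)-2-methylbut-2-enoate, via lithium chloromethyl boronate complex 17 (not isolated)
Conditions: BrCH2Cl (2 equiv), n-BuLi (1.5 equiv, slow addition), THF, −78 °C to rt
Reagents that add atoms: bromochloromethane, ClCBr
Why: Matteson homologation, in which LiCH2Cl made by Br/Li exchange in the presence of the substrate should be captured by the Lewis-acidic boron faster than by the ester carbonyls, and the borate 17 then undergoes 1,2-migration of the alkenyl group with loss of chloride on warming, leaving the ring stereocentres untouched.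

Step 12
Reactants: 18 (1R)-1-{(2R,3R)-3-acetoxy-2-[3-(pinacolatoboryl)prop-1-en-2-yl]-2,3-dihydro-1-benzofuran-5-yl}ethyl (2Z)-2-methylbut-2-enoate
Product: 20 (1R)-1-[(2R,3R)-3-acetoxy-2-(3-hydroxyprop-1-en-2-yl)-2,3-dihydro-1-benzofuran-5-yl]ethyl (2Z)-2-methylbut-2-enoate, via allyl pinacol borate 19 (not isolated)
Conditions: NaBO3·4H2O, THF/H2O (1:1), 0 °C to rt
Reagents that add atoms: sodium perborate, O=BO[O-].[Na+]
Why: perborate oxidation of the C–B bond (1,2-shift of the allyl carbon from boron to oxygen, then hydrolysis), mild enough to leave the acetate, the angelate and the alkene intact.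

Step 13
Reactants: 20 (1R)-1-[(2R,3R)-3-acetoxy-2-(3-hydroxyprop-1-en-2-yl)-2,3-dihydro-1-benzofuran-5-yl]ethyl (2Z)-2-methylbut-2-enoate
Product: 21 (1R)-1-[(2R,3R)-3-acetoxy-2-(3-oxoprop-1-en-2-yl)-2,3-dihydro-1-benzofuran-5-yl]ethyl (2Z)-2-methylbut-2-enoate (CNP0294391.3)
Conditions: MnO2 (activated, excess), CH2Cl2, rt
Reagents that add atoms: none
Why: MnO2 oxidation of the primary allylic alcohol to the α-substituted acrolein under neutral conditions, compatible with both esters, so that the sensitive enal is formed in the last step.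

**Compound list**

1 | methyl 5-acetyl-2-hydroxybenzoate | COC(=O)c1cc(C(C)=O)ccc1O | starting material
2 | propargyl bromide | C#CCBr | starting material
3 | methyl 5-acetyl-2-(prop-2-yn-1-yloxy)benzoate | COC(=O)c1cc(C(C)=O)ccc1OCC#C | intermediate
4 | methyl 5-[(1R)-1-hydroxyethyl]-2-(prop-2-yn-1-yloxy)benzoate | COC(=O)c1cc([C@@H](C)O)ccc1OCC#C | intermediate
5 | methyl 5-[(1R)-1-(tert-butyldimethylsilyloxy)ethyl]-2-(prop-2-yn-1-yloxy)benzoate | COC(=O)c1cc([C@@H](C)O[Si](C)(C)C(C)(C)C)ccc1OCC#C | intermediate
6 | {5-[(1R)-1-(tert-butyldimethylsilyloxy)ethyl]-2-(prop-2-yn-1-yloxy)phenyl}methanol | OCc1cc([C@@H](C)O[Si](C)(C)C(C)(C)C)ccc1OCC#C | intermediate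
7 | {5-[(1R)-1-(tert-butyldimethylsilyloxy)ethyl]-2-(propa-1,2-dien-1-yloxy)phenyl}methanol | OCc1cc([C@@H](C)O[Si](C)(C)C(C)(C)C)ccc1OC=C=C | intermediate
8 | 5-[(1R)-1-(tert-butyldimethylsilyloxy)ethyl]-2-(propa-1,2-dien-1-yloxy)benzaldehyde | C=C=COc1ccc([C@@H](C)O[Si](C)(C)C(C)(C)C)cc1C=O | intermediate
9 | bis(pinacolato)diboron | CC1(C)OB(OC1(C)C)B1OC(C)(C)C(C)(C)O1 | starting material
10 | (2R,3R)-5-[(1R)-1-(tert-butyldimethylsilyloxy)ethyl]-2-[1-(pinacolatoboryl)ethenyl]-3-(pinacolatoboryloxy)-2,3-dihydro-1-benzofuran | C=C(B1OC(C)(C)C(C)(C)O1)[C@H]1Oc2ccc([C@@H](C)O[Si](C)(C)C(C)(C)C)cc2[C@H]1OB1OC(C)(C)C(C)(C)O1 | intermediate (not isolated)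
11 | (2R,3R)-5-[(1R)-1-(tert-butyldimethylsilyloxy)ethyl]-2-[1-(pinacolatoboryl)ethenyl]-2,3-dihydro-1-benzofuran-3-ol | C=C(B1OC(C)(C)C(C)(C)O1)[C@H]1Oc2ccc([C@@H](C)O[Si](C)(C)C(C)(C)C)cc2[C@H]1O | intermediate
12 | (2R,3R)-5-[(1R)-1-(tert-butyldimethylsilyloxy)ethyl]-2-[1-(pinacolatoboryl)ethenyl]-2,3-dihydro-1-benzofuran-3-yl acetate | C=C(B1OC(C)(C)C(C)(C)O1)[C@H]1Oc2ccc([C@@H](C)O[Si](C)(C)C(C)(C)C)cc2[C@H]1OC(C)=O | intermediate
13 | (2R,3R)-5-[(1R)-1-hydroxyethyl]-2-[1-(pinacolatoboryl)ethenyl]-2,3-dihydro-1-benzofuran-3-yl acetate | C=C(B1OC(C)(C)C(C)(C)O1)[C@H]1Oc2ccc([C@@H](C)O)cc2[C@H]1OC(C)=O | intermediate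
14 | angelic acid, (2Z)-2-methylbut-2-enoic acid | C/C=C(/C)C(=O)O | starting material
15 | (2Z)-2-methylbut-2-enoic 2,4,6-trichlorobenzoic anhydride | C/C=C(/C)C(=O)OC(=O)c1c(Cl)cc(Cl)cc1Cl | intermediate (not isolated)
16 | (1R)-1-{(2R,3R)-3-acetoxy-2-[1-(pinacolatoboryl)ethenyl]-2,3-dihydro-1-benzofuran-5-yl}ethyl (2Z)-2-methylbut-2-enoate | C=C(B1OC(C)(C)C(C)(C)O1)[C@H]1Oc2ccc([C@@H](C)OC(=O)/C(C)=C\C)cc2[C@H]1OC(C)=O | intermediate
17 | lithium (chloromethyl)(alkenyl)pinacolatoborate derived from 16 | [Li+].C=C([B-]1(CCl)OC(C)(C)C(C)(C)O1)[C@H]1Oc2ccc([C@@H](C)OC(=O)/C(C)=C\C)cc2[C@H]1OC(C)=O | intermediate (not isolated)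
18 | (1R)-1-{(2R,3R)-3-acetoxy-2-[3-(pinacolatoboryl)prop-1-en-2-yl]-2,3-dihydro-1-benzofuran-5-yl}ethyl (2Z)-2-methylbut-2-enoate | C=C(CB1OC(C)(C)C(C)(C)O1)[C@H]1Oc2ccc([C@@H](C)OC(=O)/C(C)=C\C)cc2[C@H]1OC(C)=O | intermediate
19 | (1R)-1-{(2R,3R)-3-acetoxy-2-[3-(pinacolatoboryloxy)prop-1-en-2-yl]-2,3-dihydro-1-benzofuran-5-yl}ethyl (2Z)-2-methylbut-2-enoate | C=C(COB1OC(C)(C)C(C)(C)O1)[C@H]1Oc2ccc([C@@H](C)OC(=O)/C(C)=C\C)cc2[C@H]1OC(C)=O | intermediate (not isolated)
20 | (1R)-1-[(2R,3R)-3-acetoxy-2-(3-hydroxyprop-1-en-2-yl)-2,3-dihydro-1-benzofuran-5-yl]ethyl (2Z)-2-methylbut-2-enoate | C=C(CO)[C@H]1Oc2ccc([C@@H](C)OC(=O)/C(C)=C\C)cc2[C@H]1OC(C)=O | intermediate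
21 | (1R)-1-[(2R,3R)-3-acetoxy-2-(3-oxoprop-1-en-2-yl)-2,3-dihydro-1-benzofuran-5-yl]ethyl (2Z)-2-methylbut-2-enoate | C=C(C=O)[C@H]1Oc2ccc([C@@H](C)OC(=O)/C(C)=C\C)cc2[C@H]1OC(C)=O | target

**Step count**

Total: 13 steps. Longest linear sequence: 13 steps (1 to 21).

**Steps most likely to fail**

1. Step 7. The cyclisation may proceed with poor control of the formyl face, or the allylcopper may equilibrate its geometry before ring closure, so that ring stereoisomers accompany 11. Fallback: the route sets out from 11 as obtained, a mixture of ring stereoisomers, and moves the stereocontrol from the C–C bond formation to a ketone reduction. Oxidation with Dess–Martin periodinane (NaHCO3, CH2Cl2, 0 °C) should give 5-[(1R)-1-(tert-butyldimethylsilyloxy)ethyl]-2-[1-(pinacolatoboryl)ethenyl]-1-benzofuran-3(2H)-one F1, in which C2 lies next to the ketone and the ring oxygen and epimerises readily. Asymmetric transfer hydrogenation with dynamic kinetic resolution (RuCl[(S,S)-TsDPEN](p-cymene), HCO2H/Et3N, CH2Cl2, rt, kept short so that reduction outpaces migration of the alkene into conjugation) should reduce the ketone cis to the C2 substituent and funnel all isomers into the (2R,3R) alcohol. The fallback rejoins the route at 11.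

2. Step 11. The lithium carbenoid, or n-BuLi before exchange, may attack the acetate or angelate carbonyl in competition with borate formation. Fallback: from 16, the lithium reagent is avoided altogether by replacing the homologation–oxidation sequence with a carbonylation. Iododeboronation (NaI, TsN(Cl)Na (chloramine-T), THF/H2O, rt) should give (1R)-1-[(2S,3R)-3-acetoxy-2-(1-iodoethenyl)-2,3-dihydro-1-benzofuran-5-yl]ethyl (2Z)-2-methylbut-2-enoate F2 (same spatial arrangement; the C2 descriptor changes only because iodine outranks oxygen). Palladium-catalysed reductive carbonylation (Pd(PPh3)4, CO 1 atm, Bu3SnH added slowly, THF, 50 °C) should then convert the alkenyl iodide directly into the enal. The fallback rejoins the route at 21, bypassing steps 11 to 13.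

3. Step 10. The angeloyl unit may isomerise from Z to E during acyl transfer at 75 °C, or the slow acylation may allow thermal loss of AcOH from C3. Fallback: from 13, the Z-alkene is built after the ester bond instead of being transferred intact. Steglich esterification with 2-[bis(2,2,2-trifluoroethoxy)phosphoryl]propanoic acid (DCC, DMAP cat., CH2Cl2, 0 °C to rt) should give (1R)-1-{(2R,3R)-3-acetoxy-2-[1-(pinacolatoboryl)ethenyl]-2,3-dihydro-1-benzofuran-5-yl}ethyl 2-[bis(2,2,2-trifluoroethoxy)phosphoryl]propanoate F3 (mixture of epimers at the phosphonate carbon, of no consequence). Still–Gennari olefination (KN(SiMe3)2, 18-crown-6, THF, −78 °C; then CH3CHO) should deliver the (Z)-2-methylbut-2-enoate selectively. The fallback rejoins the route at 16.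

**Further compounds**

F1 | step 7 | 5-[(1R)-1-(tert-butyldimethylsilyloxy)ethyl]-2-[1-(pinacolatoboryl)ethenyl]-1-benzofuran-3(2H)-one (C2 epimers interconverting) | C=C(B1OC(C)(C)C(C)(C)O1)C1Oc2ccc([C@@H](C)O[Si](C)(C)C(C)(C)C)cc2C1=O
F2 | step 11 | (1R)-1-[(2S,3R)-3-acetoxy-2-(1-iodoethenyl)-2,3-dihydro-1-benzofuran-5-yl]ethyl (2Z)-2-methylbut-2-enoate | C=C(I)[C@H]1Oc2ccc([C@@H](C)OC(=O)/C(C)=C\C)cc2[C@H]1OC(C)=O
F3 | step 10 | (1R)-1-{(2R,3R)-3-acetoxy-2-[1-(pinacolatoboryl)ethenyl]-2,3-dihydro-1-benzofuran-5-yl}ethyl 2-[bis(2,2,2-trifluoroethoxy)phosphoryl]propanoate | C=C(B1OC(C)(C)C(C)(C)O1)[C@H]1Oc2ccc([C@@H](C)OC(=O)C(C)P(=O)(OCC(F)(F)F)OCC(F)(F)F)cc2[C@H]1OC(C)=O
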